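## Analysis of the target

- Target 20 is a 5,7,2'-trihydroxyisoflavone: rings A and C form the chromone and ring B is the 3-aryl group. Ring B carries an angularly fused 3-hydroxy-2,2-dimethyldihydropyran (ring D) across C3' and C4', so ring B with ring D is a 3,5-dihydroxy-2,2-dimethylchroman-6-yl unit (chroman numbering is used for this part below).
- The only stereocenter is the carbinol carbon C3 of ring D, which is (S). It sits between the benzylic CH2 (C4) and the quaternary C2 and has no stereochemical partner, so it must be set by absolute control.
- Ring C is opened by hydroxide or alkoxide and its C2–C3 double bond can be hydrogenated. Ring A is a free phloroglucinol-type nucleus that is easily C-functionalised. Ring B is an electron-rich resorcinol diether.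
- The 2'-hydroxyl is close enough to attack the carbon that becomes C2 of ring C, which would give a benzofuran, so it must stay masked until ring C is closed. The secondary alcohol must be masked against formylation and sulfonylation in the same step.
- The difficulty is to combine three things without a long protecting-group sequence: regiocontrolled fusion of ring D between the two ring B oxygens, enantiocontrol at an isolated carbinol, and the unprotected 5,7-dihydroxy pattern.
- The strategy rests on ring A. C4a carries the acyl carbon C4, and C5, C7 and C8a carry oxygen. This is the alternating pattern of a linear tetraketide. C8a, C8, C7, C6, C5, C4a, C4 and C3 map onto an eight-carbon 3,5,7-trioxo ester chain, which a 6-(2-oxoalkyl)-4-hydroxy-2-pyrone holds in lactone-masked form. Ring A can therefore be made by a Claisen closure that forms C4a–C5.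

## Retrosynthetic reasoning

**20 ⇒ 19.** The two benzyl ethers (on the ring B phenol and on the ring D alcohol) are removed last in one hydrogenolysis. Benzyl is used on the C3 oxygen rather than a silyl group because ring C closure uses a boron fluoride Lewis acid with free phenols, which releases fluoride capable of cleaving a silyl ether. Using the same group on both oxygens also saves a deprotection step.

**19 ⇒ 18.** Ring C is cut at C2 (bonds C2–C3 and O1–C2). This leaves the deoxybenzoin 18 and a one-carbon electrophile derived from a formamide. Ring A of 18 is symmetric, so either ortho hydroxyl gives the same chromone, and the benzyl ether on ring B blocks the competing five-membered closure.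

**18 ⇒ 16 (through 17).** The C4a–C5 bond of ring A is cut. This is the disconnection that carries the strategy. Opening 18 there gives the triketo ester 17, which is the methanolysis product of the pyrone 16. The forward step must open the lactone, make the carbon between the two ketones nearest ring B attack the ester carbon, and avoid the aldol closures of the same chain. All three ring A oxygens then arrive in place, with no electrophilic substitution on a preformed triphenol and no ring A protecting groups.

**16 ⇒ 12 + 13.** The bond between the pyrone side-chain CH2 and the ketone carbon is cut. This gives the dianion 14 of commercial pyrone 13 and an arylacetyl electrophile. The N-methoxy-N-methylamide 12 is chosen over an ester because its adduct 15 stays tetrahedral until the quench, so the acidic product never meets the dianion. Addition to such chelating amides also competes well with removal of their benzylic protons.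

**12 ⇒ 8.** The amide is traced through acid 11 and nitrile 10 to the aldehyde 8 by a one-carbon homologation. Both benzyl ethers are already in place at 8 because the aldehyde stage has no acidic C–H. The hindered ring D alcohol can therefore be benzylated through its alkoxide there, which would not be possible once the arylacetic CH2 exists.

**8 ⇒ 4 (through 7, 6 and 5).** The C3–O bond of ring D, and with it the stereocenter, is traced to the chromene 4 by enantioselective epoxidation to 5 and hydride cleavage of the benzylic C4–O bond. 2,2-Dimethylchromenes are among the best substrates for manganese salen epoxidation. The reduction is placed early, when nothing else in the molecule is reducible apart from the aldehyde, which is simply re-formed from diol 6 by a benzylic-selective oxidation to 7.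

**4 ⇒ 3 ⇒ 1 + 2.** Ring D is cut at O1–C2 and C4–C4a, giving 1 and 2. The hydrogen bond between the 2-hydroxyl and the formyl group of 1 directs the annulation to the carbon between the two oxygens and through the 4-oxygen. This gives the angular fusion and leaves free the hydroxyl that becomes the 2'-oxygen of 20.

## Alternatives that were turned down

**Alternative 1:** Ring B is disconnected at C1'–C2', C2'–C3' and C4'–C5' and assembled on a finished chromone by a photochemical benzannulation.
- Forward key step: irradiation of the chromonyl diazo enone A2 triggers a Wolff rearrangement to a vinylketene. This adds the prenyl-substituted siloxyalkyne A3 in a [2+2] fashion, and the cyclobutenone opens and recloses by a 6π process to give the phenol A1.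
- For it: it is convergent, and it places the 2'-hydroxyl, the prenyl group and the 4'-oxygen on ring B without any regiochemical doubt. On convergence it is stronger than the chosen route.
- Against it: A1 still lacks ring D and the stereocenter. The prenyl group would have to be epoxidised enantioselectively and closed in the 6-endo sense by the 4'-oxygen, while the adjacent 2'-hydroxyl and the 5-exo pathway both compete. A2 and A3 each need several steps, and the chromone is itself a photoactive enone.
- Comparison: the chosen route sets the stereocenter on a cyclic cis-alkene, where reagent control is most dependable, and closes ring D with no regiochemical question.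

**Alternative 2:** The C3–O bond of ring D is disconnected last, on the intact isoflavone.
- Forward key step: the chromene triacetate A4 is epoxidised with (S,S)-(salen)MnCl (trivalent manganese) with a peracid and an amine N-oxide at low temperature, which should give the (3S,4S)-epoxide A5.
- For it: it is the shortest plan, it uses the same stereodefining reaction as the chosen route, and it carries no stereocenter through the synthesis. On step economy it is stronger.
- Against it: A5 must then lose its C4 oxygen regioselectively in a molecule that holds a reducible chromone double bond and three aryl acetates. Aluminium hydrides are excluded, hydrogenolysis threatens ring C, and the acetoxy group peri to C4 can take part in opening the electron-rich benzylic epoxide.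
- Comparison: the chosen route does the same epoxide reduction early, with a strong hydride and no competing functionality, and offers crystalline early intermediates at which enantiomeric purity could be raised.

**Alternative 3:** Ring D is disconnected at the aryl–oxygen bond.
- Forward key step: Pd(OAc)2 with 2-(di-tert-butylphosphino)-1,1'-binaphthyl and Cs2CO3 would couple the tertiary hydroxyl of the chiral-pool bromoarene A6 with the ortho C–Br bond, by oxidative addition to zerovalent palladium and C–O reductive elimination, to give the chroman A7.
- For it: the configuration comes from the chiral pool with no question of enantioselectivity, which is stronger than a catalytic epoxidation. The chroman could later be metalated next to the acetal oxygen and cross-coupled.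
- Against it: the etherification joins a hindered tertiary alkoxide to a 1,2,3-trisubstituted arene, where reductive elimination is slow and hydrodehalogenation competes. The side chain of A6 needs its own multistep preparation. Ring A would still come from a protected triphenol with later deprotection.
- Comparison: the chosen route makes ring D in one step from 1 and 2, needs no precious-metal bond formation, and brings in ring A unprotected.

Key step: step 11

Assumption: (S,S)-(salen)MnCl is taken to attack the face of 4 that leads to the (3S,4S)-epoxide, as with other 2,2-dimethylchromenes; if the sense proved opposite, the (R,R)-complex would be used.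

## Route

Step 1
Reactants: 1 2,4-dihydroxybenzaldehyde; 2 3-methylbut-2-enal
Product: 3 5-hydroxy-2,2-dimethyl-2H-chromene-6-carbaldehyde
Conditions: pyridine, 140 °C, sealed tube
Reagents that add atoms: none
Why: Base-mediated chromenylation: aldol-type C-alkylation at the carbon between the two hydroxyls, dehydration to an ortho-quinone methide and oxa-6π electrocyclization. The 2-hydroxyl is held in a hydrogen bond to the formyl group, so the ring should close through the 4-oxygen and give the angular chromene with the chelated hydroxyl free.

Step 2
Reactants: 3 5-hydroxy-2,2-dimethyl-2H-chromene-6-carbaldehyde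
Product: 4 5-(benzyloxy)-2,2-dimethyl-2H-chromene-6-carbaldehyde
Conditions: BnBr, K2CO3, DMF, 60 °C
Reagents that add atoms: benzyl bromide BrCc1ccccc1
Why: Williamson etherification of the chelated phenol; warm DMF with carbonate is enough to break the hydrogen bond, and the phenol must be capped before the oxidation in step 3.

Step 3
Reactants: 4 5-(benzyloxy)-2,2-dimethyl-2H-chromene-6-carbaldehyde
Product: 5 (3S,4S)-5-(benzyloxy)-3,4-epoxy-2,2-dimethylchroman-6-carbaldehyde
Conditions: (S,S)-(salen)MnCl [chloro complex of trivalent manganese with the (S,S)-1,2-cyclohexanediamine bis(3,5-di-tert-butylsalicylaldimine) ligand] (5 mol%), 4-phenylpyridine N-oxide (20 mol%), aq. NaOCl buffered at pH 11.3, CH2Cl2, 0 °C; crude epoxide passed through basic alumina and used at once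
Reagents that add atoms: sodium hypochlorite [Na+].[O-]Cl
Why: Jacobsen–Katsuki epoxidation of a cis-disubstituted, aryl-conjugated cyclic alkene, the substrate class for which this catalyst is most selective. The alkene approaches the manganese oxo unit side-on over the diamine bridge, and the (S,S)-ligand should deliver oxygen to the face that gives the (3S,4S)-epoxide, which fixes C3. The cold, buffered, two-phase medium should leave the non-enolisable aldehyde untouched.

Step 4
Reactants: 5 (3S,4S)-5-(benzyloxy)-3,4-epoxy-2,2-dimethylchroman-6-carbaldehyde
Product: 6 (3S)-5-(benzyloxy)-6-(hydroxymethyl)-2,2-dimethylchroman-3-ol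
Conditions: LiAlH4, THF, 0 °C to rt; aq. NaOH work-up
Reagents that add atoms: none
Why: Hydride opening of the aryl epoxide by SN2 attack at benzylic C4, which is activated by the arene and is not shielded by the gem-dimethyl group that blocks C3. The C3–O bond is not touched, so C3 keeps its (S) configuration. The aldehyde is reduced in the same operation and restored in step 5.

Step 5
Reactants: 6 (3S)-5-(benzyloxy)-6-(hydroxymethyl)-2,2-dimethylchroman-3-ol
Product: 7 (3S)-5-(benzyloxy)-3-hydroxy-2,2-dimethylchroman-6-carbaldehyde
Conditions: activated MnO2, CH2Cl2, rt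
Reagents that add atoms: none
Why: MnO2 oxidises benzylic alcohols selectively; the saturated secondary alcohol of ring D should not react.

Step 6
Reactants: 7 (3S)-5-(benzyloxy)-3-hydroxy-2,2-dimethylchroman-6-carbaldehyde
Product: 8 (3S)-3,5-bis(benzyloxy)-2,2-dimethylchroman-6-carbaldehyde
Conditions: NaH, BnBr, Bu4NI (cat.), DMF, 0 °C to rt
Reagents that add atoms: benzyl bromide BrCc1ccccc1
Why: Williamson etherification of the hindered secondary alkoxide, helped by iodide catalysis. It is done here because 7 has no acidic C–H and a non-enolisable aldehyde, so the alkoxide cannot be diverted into C-alkylation.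

Step 7
Reactants: 8 (3S)-3,5-bis(benzyloxy)-2,2-dimethylchroman-6-carbaldehyde
Product: 10 2-[(3S)-3,5-bis(benzyloxy)-2,2-dimethylchroman-6-yl]acetonitrile, via tosylvinyl formamide 9 (not isolated)
Conditions: TosMIC, KOC(CH3)3, DME, −40 °C; then CH3OH, reflux
Reagents that add atoms: p-toluenesulfonylmethyl isocyanide [C-]#[N+]CS(=O)(=O)c1ccc(C)cc1
Why: Van Leusen reductive cyanation: the isocyanide anion adds to the aldehyde, and the oxazoline opens to 9. Methanolysis then removes the formyl group and the sulfinate, leaving the nitrile with one more carbon. The conditions are basic throughout and suit the benzyl ethers and the chroman.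

Step 8
Reactants: 10 2-[(3S)-3,5-bis(benzyloxy)-2,2-dimethylchroman-6-yl]acetonitrile
Product: 11 2-[(3S)-3,5-bis(benzyloxy)-2,2-dimethylchroman-6-yl]acetic acid
Conditions: KOH, EtOH–H2O, reflux; then aq. HCl
Reagents that add atoms: water O
Why: Alkaline hydrolysis of an arylacetonitrile; the ethers and the stereocenter are inert to hydroxide.

Step 9
Reactants: 11 2-[(3S)-3,5-bis(benzyloxy)-2,2-dimethylchroman-6-yl]acetic acid
Product: 12 2-[(3S)-3,5-bis(benzyloxy)-2,2-dimethylchroman-6-yl]-N-methoxy-N-methylacetamide
Conditions: CH3NH(OCH3)·HCl, EDC·HCl, HOBt (cat.), N-methylmorpholine, CH2Cl2, 0 °C to rt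
Reagents that add atoms: N,O-dimethylhydroxylamine hydrochloride CNOC.Cl
Why: Carbodiimide amide coupling to the Weinreb amide, the acyl donor needed for step 10.

Step 10
Reactants: 12 2-[(3S)-3,5-bis(benzyloxy)-2,2-dimethylchroman-6-yl]-N-methoxy-N-methylacetamide; 13 4-hydroxy-6-methyl-2H-pyran-2-one
Product: 16 6-{3-[(3S)-3,5-bis(benzyloxy)-2,2-dimethylchroman-6-yl]-2-oxopropyl}-4-hydroxy-2H-pyran-2-one, via dilithio pyrone dianion 14 (not isolated), via lithium hemiaminal adduct 15 (not isolated)
Conditions: 13 (2.2 equiv), LDA (4.5 equiv), THF, −78 to −20 °C; then 12, −78 to 0 °C; cold aq. HCl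
Reagents that add atoms: none
Why: Claisen-type C-acylation of the pyrone dianion at its methyl carbon, the most basic and most nucleophilic site. The chelated adduct 15 should persist until the quench, so the acidic product is never formed in the presence of 14, and carbonyl addition to a chelating amide is expected to outrun removal of its benzylic protons.

Step 11
Reactants: 16 6-{3-[(3S)-3,5-bis(benzyloxy)-2,2-dimethylchroman-6-yl]-2-oxopropyl}-4-hydroxy-2H-pyran-2-one
Product: 18 2-[(3S)-3,5-bis(benzyloxy)-2,2-dimethylchroman-6-yl]-1-(2,4,6-trihydroxyphenyl)ethan-1-one, via magnesium-chelated triketo ester 17 (not isolated)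
Conditions: Mg(OCH3)2 (8 equiv), CH3OH, reflux; then cold aq. HCl
Reagents that add atoms: none
Why: Methoxide should open the lactone carbonyl of the pyrone to give the 3,5,7-trioxo ester 17, held as a magnesium bis-enolate chelate. The carbanion at C6 of the chain, between the two ketones nearest ring B, then attacks the ester carbon C1; methoxide leaves, and enolisation of the cyclohexanetrione gives aromatic ring A with the new C4a–C5 bond. The closest known reaction type is the magnesium methoxide cyclisation of 6-(2-oxoalkyl)-4-hydroxy-2-pyrones and of 3,5,7-triketo esters to acylphloroglucinols, the laboratory counterpart of the polyketide Claisen cyclisation. The ring closes in the 6-exo-trig mode, with the ester carbonyl exocyclic to the forming ring. No stereocenter is formed and C3 of ring D is remote and not epimerisable. The step needs Claisen closure to beat two aldol closures (ester-side methylene C2 onto ketone C7, and benzylic C8 onto ketone C3) and retro-Claisen cleavage. In the magnesium chelate the two most acidic methylenes, C4 and C6, are the ionised ones. The ketone carbons are bound as enolates and so are poor electrophiles, which leaves the ester carbon as the only good acceptor. The benzylic C8 is far less acidic than C6, and the chelation also protects the 1,3-diketone from methoxide cleavage.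

Step 12
Reactants: 18 2-[(3S)-3,5-bis(benzyloxy)-2,2-dimethylchroman-6-yl]-1-(2,4,6-trihydroxyphenyl)ethan-1-one
Product: 19 3-[(3S)-3,5-bis(benzyloxy)-2,2-dimethylchroman-6-yl]-5,7-dihydroxy-4H-chromen-4-one
Conditions: BF3·OEt2 (6 equiv), DMF, rt; then CH3SO2Cl (3 equiv) in DMF, 60 °C; then H2O
Reagents that add atoms: N,N-dimethylformamide CN(C)C=O
Why: One-carbon insertion into a 2-hydroxydeoxybenzoin. BF3 binds the chelated hydroxy ketone, which activates the methylene and shields ring A from C-formylation. The iminium salt from DMF and CH3SO2Cl attacks the methylene, a ring A hydroxyl adds to the new carbon, and dimethylamine is lost. Ring A is symmetric, so only one chromone can form, and the benzyl ether on ring B prevents benzofuran closure.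

Step 13
Reactants: 19 3-[(3S)-3,5-bis(benzyloxy)-2,2-dimethylchroman-6-yl]-5,7-dihydroxy-4H-chromen-4-one
Product: 20 5,7-dihydroxy-3-[(3S)-3,5-dihydroxy-2,2-dimethylchroman-6-yl]-4H-chromen-4-one
Conditions: H2 (1 atm), Pd(OH)2/C, EtOAc–CH3OH, rt
Reagents that add atoms: none
Why: Hydrogenolysis of both benzyl ethers. The aryl ether should go first, and the hindered secondary ether is the reason for the hydroxide catalyst. The reaction is stopped once the second benzyl group is gone, so that the C2–C3 double bond of ring C is not reduced.

## Compound list

1 | 2,4-dihydroxybenzaldehyde | O=Cc1ccc(O)cc1O | starting material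
2 | 3-methylbut-2-enal | CC(C)=CC=O | starting material
3 | 5-hydroxy-2,2-dimethyl-2H-chromene-6-carbaldehyde | CC1(C)Oc2ccc(C=O)c(O)c2C=C1 | intermediate
4 | 5-(benzyloxy)-2,2-dimethyl-2H-chromene-6-carbaldehyde | CC1(C)Oc2ccc(C=O)c(OCc3ccccc3)c2C=C1 | intermediate
5 | (3S,4S)-5-(benzyloxy)-3,4-epoxy-2,2-dimethylchroman-6-carbaldehyde | CC1(C)Oc2ccc(C=O)c(OCc3ccccc3)c2[C@@H]2O[C@H]12 | intermediate
6 | (3S)-5-(benzyloxy)-6-(hydroxymethyl)-2,2-dimethylchroman-3-ol | CC1(C)Oc2ccc(CO)c(OCc3ccccc3)c2C[C@@H]1O | intermediate
7 | (3S)-5-(benzyloxy)-3-hydroxy-2,2-dimethylchroman-6-carbaldehyde | CC1(C)Oc2ccc(C=O)c(OCc3ccccc3)c2C[C@@H]1O | intermediate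
8 | (3S)-3,5-bis(benzyloxy)-2,2-dimethylchroman-6-carbaldehyde | CC1(C)Oc2ccc(C=O)c(OCc3ccccc3)c2C[C@@H]1OCc1ccccc1 | intermediate
9 | N-{2-[(3S)-3,5-bis(benzyloxy)-2,2-dimethylchroman-6-yl]-1-tosylethenyl}formamide (not isolated) | CC1(C)Oc2ccc(C=C(NC=O)S(=O)(=O)c3ccc(C)cc3)c(OCc3ccccc3)c2C[C@@H]1OCc1ccccc1 | intermediate
10 | 2-[(3S)-3,5-bis(benzyloxy)-2,2-dimethylchroman-6-yl]acetonitrile | CC1(C)Oc2ccc(CC#N)c(OCc3ccccc3)c2C[C@@H]1OCc1ccccc1 | intermediate
11 | 2-[(3S)-3,5-bis(benzyloxy)-2,2-dimethylchroman-6-yl]acetic acid | CC1(C)Oc2ccc(CC(=O)O)c(OCc3ccccc3)c2C[C@@H]1OCc1ccccc1 | intermediate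
12 | 2-[(3S)-3,5-bis(benzyloxy)-2,2-dimethylchroman-6-yl]-N-methoxy-N-methylacetamide | CC1(C)Oc2ccc(CC(=O)N(C)OC)c(OCc3ccccc3)c2C[C@@H]1OCc1ccccc1 | intermediate
13 | 4-hydroxy-6-methyl-2H-pyran-2-one | Cc1cc(O)cc(=O)o1 | starting material
14 | dilithium dianion of 4-hydroxy-6-methyl-2H-pyran-2-one (not isolated) | [Li+].[Li+].[CH2-]c1cc([O-])cc(=O)o1 | intermediate
15 | hemiaminal adduct of 12 and 14, formed as its lithium salt, drawn in neutral form (not isolated) | CC1(C)Oc2ccc(CC(O)(Cc3cc(O)cc(=O)o3)N(C)OC)c(OCc3ccccc3)c2C[C@@H]1OCc1ccccc1 | intermediate
16 | 6-{3-[(3S)-3,5-bis(benzyloxy)-2,2-dimethylchroman-6-yl]-2-oxopropyl}-4-hydroxy-2H-pyran-2-one | CC1(C)Oc2ccc(CC(=O)Cc3cc(O)cc(=O)o3)c(OCc3ccccc3)c2C[C@@H]1OCc1ccccc1 | intermediate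
17 | methyl 8-[(3S)-3,5-bis(benzyloxy)-2,2-dimethylchroman-6-yl]-3,5,7-trioxooctanoate, formed as its magnesium chelate (not isolated) | CC1(C)Oc2ccc(CC(=O)CC(=O)CC(=O)CC(=O)OC)c(OCc3ccccc3)c2C[C@@H]1OCc1ccccc1 | intermediate
18 | 2-[(3S)-3,5-bis(benzyloxy)-2,2-dimethylchroman-6-yl]-1-(2,4,6-trihydroxyphenyl)ethan-1-one | CC1(C)Oc2ccc(CC(=O)c3c(O)cc(O)cc3O)c(OCc3ccccc3)c2C[C@@H]1OCc1ccccc1 | intermediate
19 | 3-[(3S)-3,5-bis(benzyloxy)-2,2-dimethylchroman-6-yl]-5,7-dihydroxy-4H-chromen-4-one | CC1(C)Oc2ccc(-c3coc4cc(O)cc(O)c4c3=O)c(OCc3ccccc3)c2C[C@@H]1OCc1ccccc1 | intermediate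
20 | 5,7-dihydroxy-3-[(3S)-3,5-dihydroxy-2,2-dimethylchroman-6-yl]-4H-chromen-4-one | CC1(C)Oc2ccc(-c3coc4cc(O)cc(O)c4c3=O)c(O)c2C[C@@H]1O | target

## Step count and least certain steps

Total step count: 13. Longest linear sequence: 13 steps (1 to 20); 2 and 13 enter as single commercial compounds.

**Step 11 (key step).** The chain may close by aldol condensation instead of Claisen acylation, giving resorcylate-type rings, or the 1,3-diketone may be cleaved by methoxide, or the chain may simply re-lactonise on work-up. The benzylic methylene next to the terminal ketone is an extra acidic site that simple alkyl analogues lack. Fallback: ring A is brought in ready-made. Setting out from nitrile 10, Hoesch acylation of phloroglucinol (ZnCl2, HCl gas, Et2O, 0 °C) should give the ketiminium chloride F1. Hydrolysis of F1 in hot water returns to the route at 18. This bypasses steps 8 to 11.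

**Step 10.** Proton transfer from the benzylic CH2 of 12 to the dianion 14 may compete with addition and return both partners unchanged. Fallback: an aldehyde is used as the electrophile, since it adds faster than it is deprotonated. Setting out from 12, reduction with (i-Bu)2AlH at −78 °C should give the arylacetaldehyde F2. Aldol addition of 14 to F2 should give the hydroxyalkyl pyrone F3, and oxidation of F3 (CrO3, aq. H2SO4, acetone, 0 °C) returns to the route at 16.

**Step 3.** Three processes could hurt: slow oxidation of the aldehyde by hypochlorite, opening of the electron-rich benzylic epoxide during isolation, and reduced facial selectivity caused by the benzyloxy group peri to C4. Fallback: the aldehyde is masked. Setting out from 4, acetalisation with ethylene glycol (pyridinium tosylate, benzene, reflux) should give the dioxolane F4. The same epoxidation should give the epoxy dioxolane F5, and LiAlH4 the chromanol dioxolane F6. Mild aqueous acid then frees the aldehyde and returns to the route at 7.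

**Step 12.** The phenolic benzyl ether may be lost, or ring A may be C-formylated, under the Lewis acid and the acid released at 60 °C. Fallback: Lewis-acid-free aminomethylenation. Setting out from 18, N,N-dimethylformamide dimethyl acetal in THF at 60 °C should give the enaminone F7. Brief warming of F7 in acetic acid closes ring C and returns to the route at 19.

**Step 13.** The C2–C3 double bond of ring C may be reduced before the hindered secondary benzyl ether is fully cleaved. Fallback: Lewis acid debenzylation instead of hydrogenolysis. Setting out from 19, BCl3 with pentamethylbenzene in CH2Cl2 at −78 °C should cleave both ethers and give 20 directly. This fallback makes no new compound (entry F0).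

## Further compounds

F1 | step 11 | 2-[(3S)-3,5-bis(benzyloxy)-2,2-dimethylchroman-6-yl]-1-(2,4,6-trihydroxyphenyl)ethan-1-iminium chloride | CC1(C)Oc2ccc(CC(=[NH2+])c3c(O)cc(O)cc3O)c(OCc3ccccc3)c2C[C@@H]1OCc1ccccc1.[Cl-]
F2 | step 10 | 2-[(3S)-3,5-bis(benzyloxy)-2,2-dimethylchroman-6-yl]acetaldehyde | CC1(C)Oc2ccc(CC=O)c(OCc3ccccc3)c2C[C@@H]1OCc1ccccc1
F3 | step 10 | 6-{3-[(3S)-3,5-bis(benzyloxy)-2,2-dimethylchroman-6-yl]-2-hydroxypropyl}-4-hydroxy-2H-pyran-2-one | CC1(C)Oc2ccc(CC(O)Cc3cc(O)cc(=O)o3)c(OCc3ccccc3)c2C[C@@H]1OCc1ccccc1
F4 | step 3 | 2-[5-(benzyloxy)-2,2-dimethyl-2H-chromen-6-yl]-1,3-dioxolane | CC1(C)Oc2ccc(C3OCCO3)c(OCc3ccccc3)c2C=C1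
F5 | step 3 | 2-[(3S,4S)-5-(benzyloxy)-3,4-epoxy-2,2-dimethylchroman-6-yl]-1,3-dioxolane | CC1(C)Oc2ccc(C3OCCO3)c(OCc3ccccc3)c2[C@@H]2O[C@H]12
F6 | step 3 | (3S)-5-(benzyloxy)-6-(1,3-dioxolan-2-yl)-2,2-dimethylchroman-3-ol | CC1(C)Oc2ccc(C3OCCO3)c(OCc3ccccc3)c2C[C@@H]1O
F7 | step 12 | 2-[(3S)-3,5-bis(benzyloxy)-2,2-dimethylchroman-6-yl]-3-(dimethylamino)-1-(2,4,6-trihydroxyphenyl)prop-2-en-1-one | CC1(C)Oc2ccc(C(=CN(C)C)C(=O)c3c(O)cc(O)cc3O)c(OCc3ccccc3)c2C[C@@H]1OCc1ccccc1
F0 | step 13 | none | none
A1 | alternative 1 | 5,7-bis(benzyloxy)-3-[2-hydroxy-3-(3-methylbut-2-en-1-yl)-4-(triisopropylsilyloxy)phenyl]-4H-chromen-4-one | CC(C)=CCc1c(O[Si](C(C)C)(C(C)C)C(C)C)ccc(-c2coc3cc(OCc4ccccc4)cc(OCc4ccccc4)c3c2=O)c1O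
A2 | alternative 1 | 5,7-bis(benzyloxy)-3-[(E)-4-diazo-3-oxobut-1-en-1-yl]-4H-chromen-4-one | [N-]=[N+]=CC(=O)/C=C/c1coc2cc(OCc3ccccc3)cc(OCc3ccccc3)c2c1=O
A3 | alternative 1 | triisopropyl[(5-methylhex-4-en-1-yn-1-yl)oxy]silane | CC(C)=CCC#CO[Si](C(C)C)(C(C)C)C(C)C
A4 | alternative 2 | 3-(5-acetoxy-2,2-dimethyl-2H-chromen-6-yl)-4-oxo-4H-chromene-5,7-diyl diacetate | CC1(C)Oc2ccc(-c3coc4cc(OC(C)=O)cc(OC(C)=O)c4c3=O)c(OC(C)=O)c2C=C1
A5 | alternative 2 | 3-[(3S,4S)-5-acetoxy-3,4-epoxy-2,2-dimethylchroman-6-yl]-4-oxo-4H-chromene-5,7-diyl diacetate | CC1(C)Oc2ccc(-c3coc4cc(OC(C)=O)cc(OC(C)=O)c4c3=O)c(OC(C)=O)c2[C@@H]2O[C@H]12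
A6 | alternative 3 | (3S)-4-[2-bromo-6-(methoxymethoxy)phenyl]-3-(tert-butyldimethylsilyloxy)-2-methylbutan-2-ol | CC(C)(O)[C@H](Cc1c(Br)cccc1OCOC)O[Si](C)(C)C(C)(C)C
A7 | alternative 3 | (S)-3-(tert-butyldimethylsilyloxy)-5-(methoxymethoxy)-2,2-dimethylchroman | CC1(C)Oc2cccc(OCOC)c2C[C@@H]1O[Si](C)(C)C(C)(C)C
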